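The runs are calculated from invented constants; the scatter is artificial.

50.4% of the first end groups charged is the mean reading of links in the green run, and the readings are flat from the first one on, within their scatter. So I carry one number for that level.

| setting | green | grey | ochre | amber | larch | elm | ash |
|---|---|---|---|---|---|---|---|
| first end groups | 0.23 M | 0.15 M | 0.35 M | 0.23 M | 0.23 M (fed, over 12 min) | 0.23 M | 0.23 M |
| second end groups | 0.218 M | 0.218 M | 0.218 M | 0.11 M | 0.218 M | 0.218 M (fed, over 12 min) | 0.218 M |
| remark | run made earlier | run made earlier | run made earlier | run made earlier | all else is in the flask from the start; the feed brings no volume worth counting | all else is in the flask from the start; the feed brings no volume worth counting | everything together at the start |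
| time |  |  |  |  | 20 min | 20 min | 20 min |

| green: time / min | green: links / % | grey: time / min | grey: links / % | ochre: time / min | ochre: links / % | amber: time / min | amber: links / % |
|---|---|---|---|---|---|---|---|
| 1.00 | 51.6 | 4.00 | 61.8 | 1.50 | 43.0 | 1.50 | 32.3 |
| 2.00 | 49.5 | 8.00 | 60.1 | 3.00 | 43.0 | 3.00 | 35.3 |
| 3.00 | 50.0 | 12.0 | 60.4 | 6.00 | 43.3 | 6.00 | 32.7 |
| 6.00 | 50.0 | 15.0 | 59.5 | 10.0 | 44.3 | 10.0 | 31.8 |
| 12.0 | 51.0 | 20.0 | 60.5 | 20.0 | 39.9 | 20.0 | 32.2 |

(readings scatter by 1 percentage point)

* the flask that comes out highest in amount of links, in percent of the first end groups charged, or "all alike" when all lie within 1.5 percentage points (larch / elm / ash / all alike)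
* links at the end, in percent of the first end groups charged, larch
* links at the end, in percent of the first end groups charged, elm
* links at the end, in percent of the first end groups charged, ash



Let x be links as a fraction of the first end groups charged, and r the second end groups charged per first end group. I read a balance quotient, x squared over (the first end groups left) times (the second end groups left), both as fractions of the first charge. The zero of this scale is a quotient of 1, where the level is r/(r+1). For ash, r is 0.948, so the zero level is 48.7%.

Green reads 1.16. Grey, at 60.5%, reads 1.09. Amber, at 32.9%, reads 1.07. Ochre, at 42.7%, reads 1.62, higher than the others, so I keep it out. The mean of the other runs is my balance quotient (the usual equilibrium constant), 1.11.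

I expect ash to climb steeply and to have its knee before 1.00 min, as the green run, with the same charge, does. My quotient puts the ash level at 49.9%. I expect larch to start near the slope of its feed, 0.0833 min⁻¹ of the charge. At 6.00 min my quotient puts larch at 33.5%. At that time it puts elm at 32.9%, a little lower than larch. By the same reckoning larch and elm reach the ash level at 12 min. Because the 8.00 min left exceed the 1.00 min by which the green run reads flat, I expect the same level in each: thermodynamic control.

The forecast gives larch 50.5%, elm 50.5%, ash 50.4% and all alike, “so all three should reach the same balance”; its ash lies above mine by 0.50 percentage points.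

Larch, elm and ash end at 50.5%, 50.5% and 50.5%, so the answer is all alike.

    first end groups + second end groups ⇌ links + by-product (K = 1.10, k = 5.20 M⁻¹ s⁻¹)
    crystals ⇌ by-product, rate k2*(cs2 - [by-product]) while solid is left; crystals form when [by-product] > cs2 (solubility = 0.110 M, k = 0.0600 s⁻¹)

Larch at 10.0 min, still in its feed, holds links 45.4%, first end groups 38.0%, and second end groups 52.1% of their own charge. In the quotient these give 1.10, near my 1.11. The larch answer moves by 5 points with second end groups at 0.184 M or 0.252 M.

The neighbour flask is larch with 0.054 M of second end groups, so r is 0.235. The quotient gives 19.3% of links, and that neighbour flask gives 19.3%.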